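Reagent is the easy part: it enters no rate but that of its own transfer, so the target does not feel it, and with 18.0 transfer times in the run it ends at >99.9% of saturation.

solid substrate 2.0 M; gas 200 mM (held); time 5.0 d

    starting material → side product (k1 = 0.044 h⁻¹)
    starting material → target (k2 = 0.23 h⁻¹)
    starting material ⇌ intermediate (K3 = 0.69, k3 = 0.0067 h⁻¹)
    gas ⇌ reagent, rate k4*(csat - [reagent]) (k4 = 0.15 h⁻¹, csat = 200 mM)
    solid substrate ⇌ starting material, rate k5*(cs5 - [starting material]) while solid is left; crystals form when [starting material] > cs5 (cs5 = 0.64 M, k5 = 0.0059 h⁻¹)
    target → over-reaction product (k6 = 0.0052 h⁻¹)

- the target standing at 5.0 d, as a percentage of the solid substrate charged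
- concentration of reagent in solution at 5.0 d, in percent of saturation

The other rate constants, turned into half-lives, differ in how well they must be known:

| Path | Half-life | Error reaches the target |
|---|---|---|
| dissolution | 117 h | in full |
| to target | 0.13 d | through a share |
| to side product | 15.8 h | through a share |
| over-reaction | 5.6 d | in part |
| to intermediate (forward step) | 4.3 d | slightly |

Dissolution is the rate-limiting step, since starting material has a far shorter half-life by the way to target than dissolution has. Starting material therefore rests at a low quasi-steady level, and an error in the dissolution coefficient or the solubility passes fully into the target. The ways to target and side product divide the feed between them, and over-reaction trims the result over a run comparable with its half-life.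

By this reckoning, with the way to intermediate left out, c(starting material) rests near 13.5 mM, and target is made at 3.10 mM h⁻¹. Set against first-order loss, this gives 277 mM, the feed-limited target concentration: the make rate times the target's mean lifetime times the approach to its plateau. That is 13.8% of the charge, while dissolution into a solution kept empty can deliver at most 22.7% of it by 5.0 d. The charge does not enter the feed-limited target concentration while solid remains.

The forecast gives 13.4% for the target, a little below this reckoning, and 100% of saturation for reagent, and holds that “Dissolution is the bottleneck”.

The flask gives 13.4% for the target, 0.48 percentage points under the reckoning, and 100% of saturation for reagent. At 2.50 d starting material was made 1.00 times as fast as it was used up. Carried to 10.0 d, the feed-limited target concentration gives 21.3% of the charge, and the flask holds 20.9%.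

For the neighbour flask with 1.2 M of solid substrate, the same feed-limited target concentration gives 23.1% of its charge. That neighbour flask gives 22.3% for the target, with 64% of its charge still there, solid or dissolved.

(Its constants were chosen freely, and the outcome is calculated.)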